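C1 CMe2, C2 CHBr, C3 CH2, C4 CHCl, C5 ring sp2 carbon, C6 CHCl, C7 exocyclic CH, C8 CH2Br; the only ring is the cyclohexane C1–C6.
The plan rests on the C2–Br bond, which sits on a secondary ring carbon directly beside the quaternary C1 (no SN2 access), and on the C4 chloride beside C5: C3–C4 and C2–Br are disconnected in one radical event, back to an acyclic bromochloromethyl ketone (carbonyl at C5) whose C1 bears a vinyl group (C2=C3).
C6–Cl is just as neopentyl, so it is not made on the ring: it is set by SN2 inversion on the triflate of (S)-pantolactone and carried through the cyclisation as the controlling stereocentre; the lactone supplies C5, C6, C1 with both methyl groups, and C2.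
Acyclic stage: C2=C3 by Wittig methylenation of the C2 aldehyde, C4–C5 by acylation of LiCHBrCl with the C5 Weinreb amide.
After the ring (the cyclohexane, closed in step 7, the only ring-forming step): C5–C7 by vinyl addition to the ketone, then C5=C7 and C8–Br by SN2′ bromination.

Key step: step 7

Remark: (S)-pantolactone is taken as a purchasable enantiomer; the bromochloromethyl carbon of the cyclisation precursor forms as both epimers, which converge because this carbon becomes the planar radical centre C4.

Step 1
Reactants: 1 (S)-pantolactone
Product: 2 (3S)-4,4-dimethyl-2-oxooxolan-3-yl trifluoromethanesulfonate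
Conditions: Tf2O, pyridine, CH2Cl2, −20 to 0 °C
Reagents that add atoms: trifluoromethanesulfonic anhydride, O=S(=O)(OS(=O)(=O)C(F)(F)F)C(F)(F)F
Why: O-triflation (sulfonate ester formation) leaves the C–O bond and hence the configuration untouched and gives an α-acyl triflate that cannot eliminate, because its carbon lies between the carbonyl and the quaternary carbon.

Step 2
Reactants: 2 (3S)-4,4-dimethyl-2-oxooxolan-3-yl trifluoromethanesulfonate
Product: 3 (3R)-3-chloro-4,4-dimethyloxolan-2-one
Conditions: Bu4NCl (1.1 equiv), MeCN, 0 °C to rt
Reagents that add atoms: tetrabutylammonium chloride, CCCC[N+](CCCC)(CCCC)CCCC.[Cl-]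
Why: SN2 displacement of the α-acyl triflate by chloride should proceed with inversion and so set the future C6–Cl centre as (3R); the carbonyl accelerates the substitution, the five-membered ring ties the gem-dimethyl group back, and a small excess of chloride at low temperature keeps the slower degenerate chloride exchange of the product from eroding the configuration.

Step 3
Reactants: 3 (3R)-3-chloro-4,4-dimethyloxolan-2-one
Product: 4 (2R)-2-chloro-4-hydroxy-N-methoxy-N,3,3-trimethylbutanamide
Conditions: MeNH(OMe)·HCl, AlMe3, CH2Cl2, 0 °C to rt; cold dilute HCl work-up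
Reagents that add atoms: N,O-dimethylhydroxylamine hydrochloride, CNOC.Cl
Why: Weinreb aminolysis of the lactone by the aluminium amide opens the ring at the acyl carbon under Lewis-acidic, non-basic conditions that should not touch the α-chloro centre; the hydroxy amide is oxidised without delay to forestall relactonisation.

Step 4
Reactants: 4 (2R)-2-chloro-4-hydroxy-N-methoxy-N,3,3-trimethylbutanamide
Product: 5 (2R)-2-chloro-N-methoxy-N,3,3-trimethyl-4-oxobutanamide
Conditions: Dess–Martin periodinane, CH2Cl2, 0 °C to rt
Reagents that add atoms: none
Why: Dess–Martin oxidation converts the neopentyl primary alcohol into an aldehyde that has no α-hydrogen, under neutral conditions in which the α-chloro amide is inert.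

Step 5
Reactants: 5 (2R)-2-chloro-N-methoxy-N,3,3-trimethyl-4-oxobutanamide; 6 methyltriphenylphosphonium bromide
Product: 8 (2R)-2-chloro-N-methoxy-N,3,3-trimethylpent-4-enamide, via methylenetriphenylphosphorane 7 (not isolated)
Conditions: 6, KN(SiMe3)2, THF, 0 °C; then 5 (no excess of ylide), −78 to 0 °C
Reagents that add atoms: none
Why: Wittig methylenation: the non-stabilised ylide reacts with the aldehyde far faster than with the Weinreb amide, and using no excess of it at low temperature should leave the hindered C–H of the α-chloro centre alone.

Step 6
Reactants: 8 (2R)-2-chloro-N-methoxy-N,3,3-trimethylpent-4-enamide; 9 bromochloromethane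
Product: 12 (3R)-1-bromo-1,3-dichloro-4,4-dimethylhex-5-en-2-one, via bromochloromethyllithium 10 (not isolated), via lithium hemiaminal adduct 11 (not isolated)
Conditions: 9 (3 equiv), lithium 2,2,6,6-tetramethylpiperidide (2.5 equiv, added last), THF, −78 °C; then 1 M HCl, −78 °C to rt
Reagents that add atoms: none
Why: Acylation of a dihalomethyllithium carbenoid by a Weinreb amide: the amide base deprotonates CH2BrCl in the presence of 8, the carbenoid adds at −78 °C, and the chelated adduct 11 keeps the carbonyl masked until the acid quench, so neither a second addition nor base attack on the trihalo ketone should occur.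

Step 7
Reactants: 12 (3R)-1-bromo-1,3-dichloro-4,4-dimethylhex-5-en-2-one
Product: 15 (2R,4S,6S)-4-bromo-2,6-dichloro-3,3-dimethylcyclohexan-1-one, via C4 enoxyl radical 13 (not isolated), via C2 cyclohexyl radical 14 (not isolated)
Conditions: CuBr (10 mol %), tris(2-pyridylmethyl)amine (10 mol %), AIBN (10 mol %), degassed MeCN (0.02 M), 60 °C
Reagents that add atoms: none
Why: CuBr bound to tris(2-pyridylmethyl)amine (monovalent copper) abstracts the weak C–Br bond of the CHBrCl group and leaves the C–Cl bonds, the electrophilic α-chloro-α-acyl radical 13 adds to the terminal vinyl carbon C3, and the secondary radical 14 takes bromine back from the CuBr2 complex (divalent copper), which closes the cycle while AIBN only makes up for termination. The closest known reaction type is the copper-catalysed Kharasch atom-transfer radical cyclisation of α-halo ketones. The cyclohexane ring closes 6-endo-trig, the usual mode when the carbonyl lies inside the forming ring, and 5-exo closure is further disfavoured because it would make a bond to C2 right beside the quaternary C1. C4 is set in a chair transition state in which the enoxyl radical reacts as its Z rotamer (C4–Cl syn to oxygen, away from the branched C6) with the C6–Cl bond pseudo-equatorial, the arrangement with both C–Cl bonds near the carbonyl plane that a polar solvent favours, so the C4 chloride should emerge equatorial and cis to the C6 chloride. C2 is set by the C6 stereocentre through that chair: bromine should be delivered axially, anti to the axial methyl on C1 and past only the axial hydrogens on C4 and C6, which places C2–Br trans to both chlorides. The step needs 6-endo over 5-exo closure, bromine and not chlorine transfer, and the trans C2/C6 relation, which are secured by the in-ring carbonyl with the quaternary C1, by bromide being the only halide on copper, and by the chair with both chlorides equatorial; C4 is the one centre that could still be corrected afterwards by chloride exchange or through its enol.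

Step 8
Reactants: 15 (2R,4S,6S)-4-bromo-2,6-dichloro-3,3-dimethylcyclohexan-1-one; 16 vinylmagnesium bromide
Product: 18 (1S,2R,4S,6S)-4-bromo-2,6-dichloro-1-ethenyl-3,3-dimethylcyclohexan-1-ol, via vinylcerium dichloride 17 (not isolated)
Conditions: 16, CeCl3 (anhydrous), THF, −78 °C; then 15, −78 °C; aq NH4Cl at −78 °C
Reagents that add atoms: none
Why: Organocerium 1,2-addition (Imamoto conditions): the weakly basic vinylcerium reagent should add to the hindered, enolisable α,α′-dichloro ketone instead of deprotonating C4, entering C5 equatorially, away from the axial methyl on C1, to give the axial alcohol cis to both chlorides, which therefore cannot close to an epoxide; this carbinol centre disappears again in step 9.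

Step 9
Reactants: 18 (1S,2R,4S,6S)-4-bromo-2,6-dichloro-1-ethenyl-3,3-dimethylcyclohexan-1-ol
Product: 20 (1E,2S,4S,6S)-4-bromo-1-(2-bromoethylidene)-2,6-dichloro-3,3-dimethylcyclohexane, via dibromophosphite ester 19 (not isolated)
Conditions: PBr3, Et2O, −20 to 0 °C
Reagents that add atoms: phosphorus tribromide, BrP(Br)Br
Why: SN2′ bromination of a tertiary vinyl carbinol (allylic transposition): bromide attacks the unhindered terminal CH2 of dibromophosphite 19 while the two β-chlorines retard ionisation at C5, and the E geometry is expected because the CH2Br terminus turns toward C4 and away from C6, the flank crowded by the gem-dimethyl group.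

Compound list
1 | (S)-pantolactone, (3S)-3-hydroxy-4,4-dimethyloxolan-2-one | CC1(C)COC(=O)[C@H]1O | starting material
2 | (3S)-4,4-dimethyl-2-oxooxolan-3-yl trifluoromethanesulfonate | CC1(C)COC(=O)[C@H]1OS(=O)(=O)C(F)(F)F | intermediate
3 | (3R)-3-chloro-4,4-dimethyloxolan-2-one | CC1(C)COC(=O)[C@@H]1Cl | intermediate
4 | (2R)-2-chloro-4-hydroxy-N-methoxy-N,3,3-trimethylbutanamide | CON(C)C(=O)[C@H](Cl)C(C)(C)CO | intermediate
5 | (2R)-2-chloro-N-methoxy-N,3,3-trimethyl-4-oxobutanamide | CON(C)C(=O)[C@H](Cl)C(C)(C)C=O | intermediate
6 | methyltriphenylphosphonium bromide | C[P+](c1ccccc1)(c1ccccc1)c1ccccc1.[Br-] | starting material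
7 | methylenetriphenylphosphorane (not isolated) | C=P(c1ccccc1)(c1ccccc1)c1ccccc1 | intermediate
8 | (2R)-2-chloro-N-methoxy-N,3,3-trimethylpent-4-enamide | CON(C)C(=O)[C@H](Cl)C(C)(C)C=C | intermediate
9 | bromochloromethane | ClCBr | starting material
10 | bromochloromethyllithium (not isolated) | [Li]C(Cl)Br | intermediate
11 | lithium (3R)-1-bromo-1,3-dichloro-2-[methoxy(methyl)amino]-4,4-dimethylhex-5-en-2-olate (not isolated; C1 and C2 as mixtures) | [Li]OC(C(Cl)Br)(N(C)OC)[C@H](Cl)C(C)(C)C=C | intermediate
12 | (3R)-1-bromo-1,3-dichloro-4,4-dimethylhex-5-en-2-one (both C1 epimers) | ClC(Br)C(=O)[C@H](Cl)C(C)(C)C=C | intermediate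
13 | (3R)-1,3-dichloro-4,4-dimethyl-2-oxohex-5-en-1-yl radical (not isolated) | Cl[CH]C(=O)[C@H](Cl)C(C)(C)C=C | intermediate
14 | (3R,5S)-3,5-dichloro-2,2-dimethyl-4-oxocyclohexyl radical (not isolated) | CC1(C)[CH]C[C@H](Cl)C(=O)[C@@H]1Cl | intermediate
15 | (2R,4S,6S)-4-bromo-2,6-dichloro-3,3-dimethylcyclohexan-1-one | CC1(C)[C@@H](Br)C[C@H](Cl)C(=O)[C@@H]1Cl | intermediate
16 | vinylmagnesium bromide | C=C[Mg]Br | starting material
17 | vinylcerium dichloride (not isolated) | C=C[Ce](Cl)Cl | intermediate
18 | (1S,2R,4S,6S)-4-bromo-2,6-dichloro-1-ethenyl-3,3-dimethylcyclohexan-1-ol | CC1(C)[C@@H](Br)C[C@H](Cl)[C@@](O)(C=C)[C@@H]1Cl | intermediate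
19 | (1S,2R,4S,6S)-4-bromo-2,6-dichloro-1-ethenyl-3,3-dimethylcyclohexyl phosphorodibromidite (not isolated) | CC1(C)[C@@H](Br)C[C@H](Cl)[C@@](OP(Br)Br)(C=C)[C@@H]1Cl | intermediate
20 | (1E,2S,4S,6S)-4-bromo-1-(2-bromoethylidene)-2,6-dichloro-3,3-dimethylcyclohexane | CC1(C)[C@@H](Br)C[C@H](Cl)/C(=C\CBr)[C@@H]1Cl | target

Total step count: 9 steps.
Longest linear sequence: 9 steps (1 to 20).

Steps most likely to fail

Step 7 is the main risk. Bromine transfer to radical 14 may show poor facial selectivity, radical 13 may close through its other rotamer so that C4 forms as its epimer, or 13 may capture halogen before the ring closes. A C4 epimer of 15 could be returned by degenerate chloride exchange (LiCl, acetone), which should invert only the non-neopentyl C4. The fallback separates C–C bond formation from bromination by known xanthate chemistry and sets out from 12. Potassium O-ethyl xanthate (KSC(S)OEt) in acetone at 0 °C should displace the bromide to give the α-chloro-α-xanthyl ketone F1. Dilauroyl peroxide in refluxing 1,2-dichloroethane at high dilution should then effect the degenerate xanthate-transfer 6-endo cyclisation through the long-lived radical 13 to the ring xanthate F2. Radical exchange of the xanthate for bromine with ethyl 2-bromo-2-methylpropanoate and di-tert-butyl peroxide in refluxing chlorobenzene regenerates radical 14 whatever the C2 configuration of F2, and lets a bulkier bromine donor set C2. The fallback comes back to the route at 15.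

Step 9 is the second risk. The SN2′ displacement may fail to control the alkene geometry, and the HBr formed may ionise the secondary allylic chlorides. The fallback sets out from 18 and builds the alkene in stages. Oxidative allylic transposition with pyridinium chlorochromate in CH2Cl2 (Babler–Dauben) should give the enal F3, whose E and Z isomers can be separated and the unwanted one re-equilibrated with a trace of acid. Luche reduction (NaBH4, CeCl3·7H2O, MeOH, 0 °C) then gives the allylic alcohol F4. Appel bromination (CBr4, PPh3, CH2Cl2, 0 °C) substitutes at the primary carbon without transposition. The fallback comes back to the route at 20.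

Step 6 is the third risk. The amide base may deprotonate the α-chloro stereocentre and erode the C6 configuration, or break down the Weinreb amide. The fallback sets out from 8 and keeps amide bases away from the substrate. Reduction with i-Bu2AlH in THF at −78 °C should give the aldehyde F5. Bromochloromethylmagnesium chloride, made by bromine–magnesium exchange from dibromochloromethane and i-PrMgCl at −78 °C, should add to F5 to give the bromochlorohydrin F6 as a mixture at C1 and C2. Dess–Martin oxidation of the carbinol then removes the C2 stereocentre. The fallback comes back to the route at 12.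

Further compounds
F1 | step 7 | O-ethyl S-[(3R)-1,3-dichloro-4,4-dimethyl-2-oxohex-5-en-1-yl] carbonodithioate | CCOC(=S)SC(Cl)C(=O)[C@H](Cl)C(C)(C)C=C
F2 | step 7 | O-ethyl S-[(1S,3R,5S)-3,5-dichloro-2,2-dimethyl-4-oxocyclohexyl] carbonodithioate | CC1(C)[C@@H](SC(=S)OCC)C[C@H](Cl)C(=O)[C@@H]1Cl
F3 | step 9 | (2E)-2-[(2S,4S,6S)-4-bromo-2,6-dichloro-3,3-dimethylcyclohexylidene]acetaldehyde | CC1(C)[C@@H](Br)C[C@H](Cl)/C(=C\C=O)[C@@H]1Cl
F4 | step 9 | (2E)-2-[(2S,4S,6S)-4-bromo-2,6-dichloro-3,3-dimethylcyclohexylidene]ethan-1-ol | CC1(C)[C@@H](Br)C[C@H](Cl)/C(=C\CO)[C@@H]1Cl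
F5 | step 6 | (2R)-2-chloro-3,3-dimethylpent-4-enal | O=C[C@H](Cl)C(C)(C)C=C
F6 | step 6 | (3R)-1-bromo-1,3-dichloro-4,4-dimethylhex-5-en-2-ol | ClC(Br)C(O)[C@H](Cl)C(C)(C)C=C
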